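**Plan**
1. Retrosynthesis: remove the two phenolic MOM acetals; cut C4–C5 of the hexadecanoyl chain into two N-acyloxyphthalimides (C5–C16 from tridecanoic acid, C1–C4 from a glutaric half-ester); cut the benzylic O–C1 bond (opening of glutaric anhydride); cut the diaryl ether O–C bond on the benzoate ring (Ullmann); cut the C–CO2Me bond of that ring (ortho-metalation); trace the 3-OH of the benzyl ring to a bromide.
2. Enabling feature: the acyl chain is unbranched and saturated, so C4 and C5 are both plain CH2 carbons, and C4 lies three carbons from the ester carbonyl C1. Each can therefore be born as a primary radical from a carboxyl group (C4 from a glutarate made by opening the six-membered anhydride ring with the benzylic oxygen). The two benzene rings, their ethers and the esters are inert at the cathode potential of an N-acyloxyphthalimide.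
3. Forward order: the bromo ester of the benzoate ring (steps 1–2) and the MOM-protected salicylaldehyde (steps 3–4) are joined by Cu-catalysed O-arylation (step 5). Reduction, anhydride opening and NHPI activation (steps 6–8) give the core redox-active ester. Ni-electrocatalytic doubly decarboxylative coupling with the tridecanoic NHPI ester (step 9) joins the chain (step 10), and MOM removal (step 11) ends the route.
4. Rings and stereochemistry: both benzene rings are bought and no ring is formed; the target has no stereocentre and no stereogenic double bond, so nothing has to be set.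

Key step: step 10

Remark: the target is achiral, so the request for a single enantiomer is met by the constitution alone and no stereocontrol is planned.

**Step 1**
Reactants: 1 3-bromo-5-methylphenol
Product: 2 1-bromo-3-(methoxymethoxy)-5-methylbenzene
Conditions: MOMCl, i-Pr2NEt, CH2Cl2, 0 °C to rt
Reagents that add atoms: chloromethyl methyl ether, COCCl
Why: Williamson-type O-alkylation (MOM protection) of the phenol should be clean, and the acetal serves later as the ortho-directing group for step 2 and as a phenol mask that tolerates LDA, Cu/carbonate, borohydride, carbodiimide and cathodic Ni conditions.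

**Step 2**
Reactants: 2 1-bromo-3-(methoxymethoxy)-5-methylbenzene
Product: 4 methyl 2-bromo-6-(methoxymethoxy)-4-methylbenzoate, via 2-bromo-6-(methoxymethoxy)-4-methylphenyllithium 3 (not isolated)
Conditions: LDA, THF, −78 °C; then ClCO2Me, −78 °C to rt
Reagents that add atoms: methyl chloroformate, COC(=O)Cl
Why: Directed ortho-metalation: the proton flanked by Br and OMOM is the most acidic and is held by O–Li coordination, the amide base deprotonates without Br–Li exchange, −78 °C suppresses loss of LiBr to an aryne, and aryllithium 3 is acylated by methyl chloroformate so that the ester ends up para to the methyl group.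

**Step 3**
Reactants: 5 3-bromo-2-hydroxy-5-methoxybenzaldehyde
Product: 6 2,3-dihydroxy-5-methoxybenzaldehyde
Conditions: NaOH (aq.), Cu powder (cat.), reflux, Ar; then HCl (aq.)
Reagents that add atoms: sodium hydroxide, [Na+].[OH-]
Why: Copper-catalysed Ullmann-type hydroxylation of an ortho-bromophenolate (the reaction type that turns 5-bromovanillin into 5-hydroxyvanillin) should replace Br by OH, the phenolate aldehyde being inert to Cannizzaro reaction and air being excluded because the catechol is oxidisable in base.

**Step 4**
Reactants: 6 2,3-dihydroxy-5-methoxybenzaldehyde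
Product: 8 2-hydroxy-5-methoxy-3-(methoxymethoxy)benzaldehyde, via disodium 3-formyl-5-methoxybenzene-1,2-diolate 7 (not isolated)
Conditions: NaH (2.2 equiv), DMF, 0 °C; then MOMCl (1.0 equiv), 0 °C to rt; NH4Cl (aq.)
Reagents that add atoms: chloromethyl methyl ether, COCCl
Why: Regioselective O-alkylation through the dianion: the 2-phenoxide is delocalised into and chelated with the ortho formyl group, so the 3-phenoxide is the more nucleophilic oxygen and should take the single equivalent of MOMCl, as is known for 2,3-dihydroxybenzaldehyde.

**Step 5**
Reactants: 8 2-hydroxy-5-methoxy-3-(methoxymethoxy)benzaldehyde; 4 methyl 2-bromo-6-(methoxymethoxy)-4-methylbenzoate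
Product: 9 methyl 2-[2-formyl-4-methoxy-6-(methoxymethoxy)phenoxy]-6-(methoxymethoxy)-4-methylbenzoate
Conditions: CuI (cat.), N,N-dimethylglycine·HCl (cat.), Cs2CO3, 1,4-dioxane, 100 °C
Reagents that add atoms: none
Why: Ullmann diaryl ether synthesis (CuI/amino acid ligand): the ortho ester assists oxidative addition of the C–Br bond, 8 offers a single free phenol, and the non-enolisable aldehyde, the hindered methyl ester and the MOM acetals should survive Cs2CO3 at 100 °C.

**Step 6**
Reactants: 9 methyl 2-[2-formyl-4-methoxy-6-(methoxymethoxy)phenoxy]-6-(methoxymethoxy)-4-methylbenzoate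
Product: 10 methyl 2-[2-(hydroxymethyl)-4-methoxy-6-(methoxymethoxy)phenoxy]-6-(methoxymethoxy)-4-methylbenzoate
Conditions: NaBH4, MeOH/THF, 0 °C
Reagents that add atoms: none
Why: Chemoselective borohydride reduction of the aryl aldehyde to the benzylic alcohol; the doubly ortho-substituted methyl benzoate, the acetals and the ethers are inert at 0 °C.

**Step 7**
Reactants: 10 methyl 2-[2-(hydroxymethyl)-4-methoxy-6-(methoxymethoxy)phenoxy]-6-(methoxymethoxy)-4-methylbenzoate; 11 glutaric anhydride
Product: 12 5-{[2-(2-methoxycarbonyl-3-(methoxymethoxy)-5-methylphenoxy)-5-methoxy-3-(methoxymethoxy)phenyl]methoxy}-5-oxopentanoic acid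
Conditions: DMAP (cat.), CH2Cl2, rt; citric acid (aq.) work-up
Reagents that add atoms: none
Why: DMAP-catalysed ring-opening acylation of the only free hydroxyl group by the six-membered cyclic anhydride gives the half-ester in one operation, delivering C1–C4 of the future chain together with the carboxyl carbon that is to be expelled.

**Step 8**
Reactants: 12 5-{[2-(2-methoxycarbonyl-3-(methoxymethoxy)-5-methylphenoxy)-5-methoxy-3-(methoxymethoxy)phenyl]methoxy}-5-oxopentanoic acid
Product: 13 N-hydroxyphthalimide ester of 12, i.e. 1-{[2-(2-methoxycarbonyl-3-(methoxymethoxy)-5-methylphenoxy)-5-methoxy-3-(methoxymethoxy)phenyl]methyl} 5-(1,3-dioxoisoindolin-2-yl) pentanedioate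
Conditions: N-hydroxyphthalimide, DIC, DMAP (cat.), CH2Cl2, rt
Reagents that add atoms: N-hydroxyphthalimide, O=C1c2ccccc2C(=O)N1O
Why: Carbodiimide (Steglich-type) esterification of the free acid with N-hydroxyphthalimide gives the redox-active ester under neutral conditions that leave the acetals and esters intact.

**Step 9**
Reactants: 14 tridecanoic acid
Product: 15 1,3-dioxoisoindolin-2-yl tridecanoate
Conditions: N-hydroxyphthalimide, DIC, DMAP (cat.), CH2Cl2, rt
Reagents that add atoms: N-hydroxyphthalimide, O=C1c2ccccc2C(=O)N1O
Why: The same carbodiimide esterification converts the cheap fatty acid into its redox-active ester, the latent dodecyl radical.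

**Step 10**
Reactants: 13 N-hydroxyphthalimide ester of 12; 15 1,3-dioxoisoindolin-2-yl tridecanoate (3 equiv)
Product: 16 [2-(2-methoxycarbonyl-3-(methoxymethoxy)-5-methylphenoxy)-5-methoxy-3-(methoxymethoxy)phenyl]methyl hexadecanoate
Conditions: NiCl2·6H2O (20 mol%), 2,6-bis(pyrazol-1-yl)pyridine (20 mol%), AgNO3 (cat.), DMF, Mg(+)/RVC(−), undivided cell, constant current, rt; NH4Cl (aq.) work-up
Reagents that add atoms: none
Why: Cathodic electron transfer, mediated by low-valent Ni at the Ag-coated cathode, reduces each N-acyloxyphthalimide, which fragments to phthalimide anion, CO2 and a primary alkyl radical; one radical is captured by Ni, the resulting alkyl–Ni species combines with the second radical, and reductive elimination from the dialkyl–Ni(III) centre forms the C4–C5 bond while the Mg anode supplies the electrons. The closest known reaction type is the Ni-electrocatalytic doubly decarboxylative C(sp3)–C(sp3) cross-coupling of two redox-active esters, a reductive relative of the mixed Kolbe electrolysis that is established for pairs of primary alkyl partners bearing esters and ethers. No ring is closed and no stereocentre is formed, because both carbons that are joined are CH2 groups of an unbranched chain. The step needs cross- over homo-coupling and chemoselectivity: the former is not intrinsic for two primary radicals and is secured by the threefold excess of cheap 15, so that the main by-product should be non-polar tetracosane, and the latter rests on the two N-acyloxyphthalimides being the only groups reducible at this potential, whereas the aryl ethers, the benzylic and methyl esters and the MOM acetals are not. The radical from 13 sits at C4, γ to the ester carbonyl, so it is neither stabilised nor prone to β-scission, and the MOM groups keep acidic phenolic protons away from the alkyl–Ni intermediates.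

**Step 11**
Reactants: 16 [2-(2-methoxycarbonyl-3-(methoxymethoxy)-5-methylphenoxy)-5-methoxy-3-(methoxymethoxy)phenyl]methyl hexadecanoate
Product: 17 Betaethrin E, [3-hydroxy-2-(3-hydroxy-2-methoxycarbonyl-5-methylphenoxy)-5-methoxyphenyl]methyl hexadecanoate
Conditions: ZnBr2, n-PrSH, CH2Cl2, 0 °C to rt
Reagents that add atoms: none
Why: Lewis acid/thiol cleavage of the two aryl MOM acetals: ZnBr2 activates the acetal and the thiol traps the methoxymethyl cation, which prevents its Friedel–Crafts reaction with the electron-rich benzyl ring, while the benzylic hexadecanoate, the methyl ester, the aryl methyl ether and the diaryl ether are not touched.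

**Compound list**
1 | 3-bromo-5-methylphenol | Cc1cc(O)cc(Br)c1 | starting material
2 | 1-bromo-3-(methoxymethoxy)-5-methylbenzene | Cc1cc(Br)cc(OCOC)c1 | intermediate
3 | 2-bromo-6-(methoxymethoxy)-4-methylphenyllithium (not isolated) | [Li]c1c(Br)cc(C)cc1OCOC | intermediate
4 | methyl 2-bromo-6-(methoxymethoxy)-4-methylbenzoate | COC(=O)c1c(Br)cc(C)cc1OCOC | intermediate
5 | 3-bromo-2-hydroxy-5-methoxybenzaldehyde | O=Cc1cc(OC)cc(Br)c1O | starting material
6 | 2,3-dihydroxy-5-methoxybenzaldehyde | O=Cc1cc(OC)cc(O)c1O | intermediate
7 | disodium 3-formyl-5-methoxybenzene-1,2-diolate (not isolated) | O=Cc1cc(OC)cc([O-])c1[O-].[Na+].[Na+] | intermediate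
8 | 2-hydroxy-5-methoxy-3-(methoxymethoxy)benzaldehyde | O=Cc1cc(OC)cc(OCOC)c1O | intermediate
9 | methyl 2-[2-formyl-4-methoxy-6-(methoxymethoxy)phenoxy]-6-(methoxymethoxy)-4-methylbenzoate | O=Cc1cc(OC)cc(OCOC)c1Oc1cc(C)cc(OCOC)c1C(=O)OC | intermediate
10 | methyl 2-[2-(hydroxymethyl)-4-methoxy-6-(methoxymethoxy)phenoxy]-6-(methoxymethoxy)-4-methylbenzoate | OCc1cc(OC)cc(OCOC)c1Oc1cc(C)cc(OCOC)c1C(=O)OC | intermediate
11 | glutaric anhydride (oxane-2,6-dione) | O=C1CCCC(=O)O1 | starting material
12 | 5-{[2-(2-methoxycarbonyl-3-(methoxymethoxy)-5-methylphenoxy)-5-methoxy-3-(methoxymethoxy)phenyl]methoxy}-5-oxopentanoic acid | OC(=O)CCCC(=O)OCc1cc(OC)cc(OCOC)c1Oc1cc(C)cc(OCOC)c1C(=O)OC | intermediate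
13 | N-hydroxyphthalimide ester of 12 (1-arylmethyl 5-(1,3-dioxoisoindolin-2-yl) pentanedioate) | O=C(CCCC(=O)OCc1cc(OC)cc(OCOC)c1Oc1cc(C)cc(OCOC)c1C(=O)OC)ON1C(=O)c2ccccc2C1=O | intermediate
14 | tridecanoic acid | CCCCCCCCCCCCC(=O)O | starting material
15 | 1,3-dioxoisoindolin-2-yl tridecanoate | CCCCCCCCCCCCC(=O)ON1C(=O)c2ccccc2C1=O | intermediate
16 | bis-MOM ether of Betaethrin E, [2-(2-methoxycarbonyl-3-(methoxymethoxy)-5-methylphenoxy)-5-methoxy-3-(methoxymethoxy)phenyl]methyl hexadecanoate | CCCCCCCCCCCCCCCC(=O)OCc1cc(OC)cc(OCOC)c1Oc1cc(C)cc(OCOC)c1C(=O)OC | intermediate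
17 | Betaethrin E | CCCCCCCCCCCCCCCC(=O)OCc1cc(OC)cc(O)c1Oc1cc(C)cc(O)c1C(=O)OC | target

**Step count and risks**
Total steps: 11. Longest linear sequence: 8 steps (3, 4, 5, 6, 7, 8, 10, 11). Steps 1–2 join at step 5 and step 9 joins at step 10.

Steps most likely to fail:

Step 10. Cross-selectivity is statistical, so homodimerisation of the precious radical, its simple reduction to the butanoate, or hydrolysis of the activated ester before reduction may consume 13. The fallback forms the same C4–C5 bond by a two-electron cross-coupling and sets out from alcohol 10. Acylation with 4-bromobutanoyl chloride and pyridine should give the 4-bromobutanoate of 10 F1. Hydroboration of 1-dodecene with 9-BBN-H should give B-dodecyl-9-borabicyclo[3.3.1]nonane F2. A B-alkyl Suzuki–Miyaura coupling of the primary bromide with the alkylborane (Pd(OAc)2, PCy3, K3PO4·H2O, THF, rt), which tolerates esters, should return to the route at 16.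

Step 5. The phenoxide of 8 is chelated by its ortho formyl group and flanked by two substituents, so C–O bond formation at copper may stall and protodebromination of 4 may take over. The fallback moves the reduction ahead of the coupling, so that the nucleophile is an electron-rich, non-chelating phenol, and changes the metal; it sets out from 8. NaBH4 should give 2-(hydroxymethyl)-4-methoxy-6-(methoxymethoxy)phenol F3. TBSCl and imidazole should silylate the primary alcohol in preference to the hindered phenol and give 2-[(tert-butyldimethylsilyloxy)methyl]-4-methoxy-6-(methoxymethoxy)phenol F4. Pd-catalysed C–O coupling with bromide 4 (Pd(OAc)2, bulky biarylphosphine, K3PO4, toluene, 100 °C) should give the silyl ether of 10 F5. TBAF then returns to the route at 10.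

Step 4. Discrimination between the two phenoxide oxygens may be incomplete, giving the wrong mono-ether or double alkylation. The fallback protects both and differentiates on removal; it sets out from 6. Excess MOMCl and i-Pr2NEt should give 5-methoxy-2,3-bis(methoxymethoxy)benzaldehyde F6. Brief treatment with catalytic HCl in MeOH at rt should cleave selectively the acetal ortho to the formyl group, whose phenol is released into a hydrogen bond with the carbonyl, and return to the route at 8.

**Further compounds**
F1 | step 10 | [2-(2-methoxycarbonyl-3-(methoxymethoxy)-5-methylphenoxy)-5-methoxy-3-(methoxymethoxy)phenyl]methyl 4-bromobutanoate | BrCCCC(=O)OCc1cc(OC)cc(OCOC)c1Oc1cc(C)cc(OCOC)c1C(=O)OC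
F2 | step 10 | 9-dodecyl-9-borabicyclo[3.3.1]nonane | CCCCCCCCCCCCB1C2CCCC1CCC2
F3 | step 5 | 2-(hydroxymethyl)-4-methoxy-6-(methoxymethoxy)phenol | OCc1cc(OC)cc(OCOC)c1O
F4 | step 5 | 2-[(tert-butyldimethylsilyloxy)methyl]-4-methoxy-6-(methoxymethoxy)phenol | CC(C)(C)[Si](C)(C)OCc1cc(OC)cc(OCOC)c1O
F5 | step 5 | methyl 2-{2-[(tert-butyldimethylsilyloxy)methyl]-4-methoxy-6-(methoxymethoxy)phenoxy}-6-(methoxymethoxy)-4-methylbenzoate | CC(C)(C)[Si](C)(C)OCc1cc(OC)cc(OCOC)c1Oc1cc(C)cc(OCOC)c1C(=O)OC
F6 | step 4 | 5-methoxy-2,3-bis(methoxymethoxy)benzaldehyde | O=Cc1cc(OC)cc(OCOC)c1OCOC
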